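**Plan**

- Retrosynthetic cuts, in order: the two O–Si bonds; the aryl–acyl bond C4–C4a of ring C (a carbanion at C4a, stored as C4a–Br, plus a Weinreb amide hung from O1); the ether bond O1–C2; the C8–CH2 bond to the geranyl chain; the C2 carbinol back to a β-keto amide.
- Enabling feature: in ring A, C4a is ortho to C8a, the carbon that carries O1, so a carbanion at C4a lies five atoms (C8a, O1, C2, C3, C4) from the acyl carbon and closes the six-membered ring C. The other ortho position, C8, is blocked by the geranyl group.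
- Commercial 4-bromoresorcinol already carries bromine at the future C4a, and its only C–H flanked by both oxygens is the future C8, so base-directed lithiation puts the geranyl group there.
- Forward: ring A and ring B are bought; geranyl goes on C8; the (R)-β-hydroxy Weinreb amide of ring B is joined through O1–C2; ring C closes last through C4–C4a; both silyl groups are then removed.
- Stereochemistry: C2 is set as R by asymmetric transfer hydrogenation, inverted to S in the Mitsunobu etherification, and not touched afterwards (no acid, no free base). The E double bond comes with geranyl bromide.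

Key step: step 9

**Remarks**

- Atom numbers are those of the flavanone (O1, C2, C3, C4, C4a, C5 to C8, C8a). Ring A is the benzo ring, ring C the pyranone ring, ring B the 4-hydroxyphenyl ring.
- Commercial geranyl bromide is taken as the pure 2E isomer; LDA and t-BuLi are used as commercial solutions.
- The sense of induction in step 7 is assumed to follow that of simple aryl ketones with this catalyst.

**Route**

Step 1
Reactants: 1 4-bromoresorcinol (4-bromobenzene-1,3-diol)
Product: 2 1-bromo-2,4-bis(methoxymethoxy)benzene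
Conditions: MOMCl (2.5 equiv), i-Pr2NEt (3 equiv), CH2Cl2, 0 °C → rt
Reagents that add atoms: chloromethyl methyl ether, COCCl
Why: Standard O-alkylation of both phenols with an α-chloro ether under amine base gives the bis(acetal) ether, whose two OMOM groups later direct the metalation.

Step 2
Reactants: 2 1-bromo-2,4-bis(methoxymethoxy)benzene; 3 geranyl bromide [(2E)-1-bromo-3,7-dimethylocta-2,6-diene]
Product: 5 1-bromo-3-[(2E)-3,7-dimethylocta-2,6-dien-1-yl]-2,4-bis(methoxymethoxy)benzene, via aryllithium 4 (not isolated)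
Conditions: LDA (1.2 equiv), THF, −78 °C; then CuBr·SMe2 (10 mol %), 3 (1.3 equiv), −78 → 0 °C
Reagents that add atoms: none
Why: Directed ortho-metalation, in which the amide base (which does not undergo bromine–lithium exchange) removes the C–H flanked by both OMOM groups, followed by copper-assisted SN2 allylation of the aryllithium at the primary carbon of geranyl bromide with the E double bond retained.

Step 3
Reactants: 5 1-bromo-3-[(2E)-3,7-dimethylocta-2,6-dien-1-yl]-2,4-bis(methoxymethoxy)benzene
Product: 6 4-bromo-2-[(2E)-3,7-dimethylocta-2,6-dien-1-yl]benzene-1,3-diol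
Conditions: HCl (0.5 M in MeOH), MeOH, 0 °C → rt, stopped at full conversion
Reagents that add atoms: none
Why: Acid-catalyzed acetal exchange with methanol should free both phenols under dilute, cold conditions in which the trisubstituted double bonds are protonated only slowly.

Step 4
Reactants: 6 4-bromo-2-[(2E)-3,7-dimethylocta-2,6-dien-1-yl]benzene-1,3-diol
Product: 7 6-bromo-2-[(2E)-3,7-dimethylocta-2,6-dien-1-yl]-3-[(triisopropylsilyl)oxy]phenol
Conditions: TIPSCl (1.05 equiv), imidazole (2.2 equiv), CH2Cl2, 0 °C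
Reagents that add atoms: triisopropylsilyl chloride, CC(C)[Si](Cl)(C(C)C)C(C)C
Why: Silyl ether formation with the bulky chlorosilane should take place at the hydroxyl that has only one ortho substituent, leaving free the hydroxyl flanked by bromine and the geranyl group (the future O1).

Step 5
Reactants: 8 methyl 4-hydroxybenzoate
Product: 9 methyl 4-[(triisopropylsilyl)oxy]benzoate
Conditions: TIPSCl (1.1 equiv), imidazole (2.2 equiv), DMF, rt
Reagents that add atoms: triisopropylsilyl chloride, CC(C)[Si](Cl)(C(C)C)C(C)C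
Why: Routine silyl protection of a phenol, chosen because an aryl TIPS ether should survive enolates, formic acid/triethylamine, Mitsunobu conditions and t-BuLi.

Step 6
Reactants: 9 methyl 4-[(triisopropylsilyl)oxy]benzoate; 10 N-methoxy-N-methylacetamide
Product: 12 N-methoxy-N-methyl-3-oxo-3-{4-[(triisopropylsilyl)oxy]phenyl}propanamide, via lithium enolate 11 (not isolated)
Conditions: 10 (2.2 equiv), LDA (2.2 equiv), THF, −78 °C; then 9, −78 → 0 °C; AcOH
Reagents that add atoms: none
Why: Crossed Claisen condensation of the amide enolate with a non-enolizable ester, driven to completion because the β-keto amide is removed as its enolate by the second equivalent of 11.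

Step 7
Reactants: 12 N-methoxy-N-methyl-3-oxo-3-{4-[(triisopropylsilyl)oxy]phenyl}propanamide
Product: 13 (3R)-3-hydroxy-N-methoxy-N-methyl-3-{4-[(triisopropylsilyl)oxy]phenyl}propanamide
Conditions: RuCl[(R,R)-TsDPEN](p-cymene) (1 mol %), HCO2H/Et3N (5:2), DMF, rt → 40 °C
Reagents that add atoms: none
Why: Noyori asymmetric transfer hydrogenation of an aryl ketone, in which the (R,R)-diamine ruthenium hydride delivers hydride to the ketone face fixed by the CH/π contact between the aryl group and the p-cymene ligand, which for aryl ketones should give the (R)-carbinol.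

Step 8
Reactants: 7 6-bromo-2-[(2E)-3,7-dimethylocta-2,6-dien-1-yl]-3-[(triisopropylsilyl)oxy]phenol; 13 (3R)-3-hydroxy-N-methoxy-N-methyl-3-{4-[(triisopropylsilyl)oxy]phenyl}propanamide
Product: 14 (3S)-3-{6-bromo-2-[(2E)-3,7-dimethylocta-2,6-dien-1-yl]-3-[(triisopropylsilyl)oxy]phenoxy}-N-methoxy-N-methyl-3-{4-[(triisopropylsilyl)oxy]phenyl}propanamide
Conditions: PPh3 (1.5 equiv), DIAD (1.5 equiv), toluene (0.5 M), 0 °C → rt
Reagents that add atoms: none
Why: Mitsunobu etherification, in which the acidic ortho-bromophenol displaces the oxyphosphonium group by SN2 with inversion (R carbinol to S aryl ether), while the Weinreb amide keeps the C3 hydrogens poorly acidic and so limits dehydration.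

Step 9
Reactants: 14 (3S)-3-{6-bromo-2-[(2E)-3,7-dimethylocta-2,6-dien-1-yl]-3-[(triisopropylsilyl)oxy]phenoxy}-N-methoxy-N-methyl-3-{4-[(triisopropylsilyl)oxy]phenyl}propanamide
Product: 17 (2S)-8-[(2E)-3,7-dimethylocta-2,6-dien-1-yl]-7-[(triisopropylsilyl)oxy]-2-{4-[(triisopropylsilyl)oxy]phenyl}-2,3-dihydro-4H-chromen-4-one, via aryllithium 15 (not isolated), via lithium hemiaminal alkoxide 16 (not isolated)
Conditions: t-BuLi (2.1 equiv), THF, −90 → −78 °C; then AcOH (3 equiv), −78 °C → rt
Reagents that add atoms: none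
Why: t-BuLi should exchange the C4a–Br bond at −90 °C faster than it deprotonates or adds to the amide, and the aryllithium 15 then adds to the Weinreb carbonyl five atoms away to give the chelated lithium hemiaminal alkoxide 16, which cannot be attacked again and collapses to the ketone only on the acetic acid quench. The closest known reaction type is the Parham cyclization (halogen–lithium exchange followed by intramolecular acylation of the aryllithium by a Weinreb amide). Ring C closes in the 6-exo-trig mode by forming the C4–C4a bond. No new stereocenter remains in 17, because the C4 hemiaminal center of 16 is lost on collapse, and C2, set in step 8, takes part in no bond change and meets neither acid nor a free base above −78 °C. The step needs regioselectivity (C4a, not C8 or C6) and chemoselectivity (acylation of the carbanion, not proton transfer from C3–H followed by loss of the aryloxide); the first is fixed by the bromine inherited from 4-bromoresorcinol and by the geranyl group on C8, the second by the low kinetic acidity of the Weinreb amide α-hydrogens, the low temperature and the six-membered transition state. The acid-sensitive geranyl chain and both silyl ethers should be inert to these conditions.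

Step 10
Reactants: 17 (2S)-8-[(2E)-3,7-dimethylocta-2,6-dien-1-yl]-7-[(triisopropylsilyl)oxy]-2-{4-[(triisopropylsilyl)oxy]phenyl}-2,3-dihydro-4H-chromen-4-one
Product: 18 (2S)-7,4'-dihydroxy-8-geranylflavanone
Conditions: TBAF (2.4 equiv), AcOH (2.4 equiv), THF, 0 °C
Reagents that add atoms: none
Why: Fluoride cleavage of both aryl silyl ethers, buffered with acetic acid so that no phenoxide or enolate builds up that could open ring C by retro-oxa-Michael reaction and racemize C2.

**Compound list**

1 | 4-bromoresorcinol (4-bromobenzene-1,3-diol) | Oc1ccc(Br)c(O)c1 | starting material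
2 | 1-bromo-2,4-bis(methoxymethoxy)benzene | COCOc1ccc(Br)c(OCOC)c1 | intermediate
3 | geranyl bromide [(2E)-1-bromo-3,7-dimethylocta-2,6-diene] | CC(C)=CCC/C(C)=C/CBr | starting material
4 | [3-bromo-2,6-bis(methoxymethoxy)phenyl]lithium | [Li]c1c(OCOC)ccc(Br)c1OCOC | intermediate
5 | 1-bromo-3-[(2E)-3,7-dimethylocta-2,6-dien-1-yl]-2,4-bis(methoxymethoxy)benzene | CC(C)=CCC/C(C)=C/Cc1c(OCOC)ccc(Br)c1OCOC | intermediate
6 | 4-bromo-2-[(2E)-3,7-dimethylocta-2,6-dien-1-yl]benzene-1,3-diol | CC(C)=CCC/C(C)=C/Cc1c(O)ccc(Br)c1O | intermediate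
7 | 6-bromo-2-[(2E)-3,7-dimethylocta-2,6-dien-1-yl]-3-[(triisopropylsilyl)oxy]phenol | CC(C)=CCC/C(C)=C/Cc1c(O[Si](C(C)C)(C(C)C)C(C)C)ccc(Br)c1O | intermediate
8 | methyl 4-hydroxybenzoate | COC(=O)c1ccc(O)cc1 | starting material
9 | methyl 4-[(triisopropylsilyl)oxy]benzoate | COC(=O)c1ccc(O[Si](C(C)C)(C(C)C)C(C)C)cc1 | intermediate
10 | N-methoxy-N-methylacetamide | CC(=O)N(C)OC | starting material
11 | lithium enolate of N-methoxy-N-methylacetamide | C=C(O[Li])N(C)OC | intermediate
12 | N-methoxy-N-methyl-3-oxo-3-{4-[(triisopropylsilyl)oxy]phenyl}propanamide | O=C(CC(=O)N(C)OC)c1ccc(O[Si](C(C)C)(C(C)C)C(C)C)cc1 | intermediate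
13 | (3R)-3-hydroxy-N-methoxy-N-methyl-3-{4-[(triisopropylsilyl)oxy]phenyl}propanamide | O[C@@H](c1ccc(O[Si](C(C)C)(C(C)C)C(C)C)cc1)CC(=O)N(C)OC | intermediate
14 | (3S)-3-{6-bromo-2-[(2E)-3,7-dimethylocta-2,6-dien-1-yl]-3-[(triisopropylsilyl)oxy]phenoxy}-N-methoxy-N-methyl-3-{4-[(triisopropylsilyl)oxy]phenyl}propanamide | CC(C)=CCC/C(C)=C/Cc1c(O[Si](C(C)C)(C(C)C)C(C)C)ccc(Br)c1O[C@H](c1ccc(O[Si](C(C)C)(C(C)C)C(C)C)cc1)CC(=O)N(C)OC | intermediate
15 | aryllithium from 14 (lithium in place of bromine at the future C4a) | CC(C)=CCC/C(C)=C/Cc1c(O[Si](C(C)C)(C(C)C)C(C)C)ccc([Li])c1O[C@H](c1ccc(O[Si](C(C)C)(C(C)C)C(C)C)cc1)CC(=O)N(C)OC | intermediate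
16 | lithium alkoxide of the (2S)-4-[methoxy(methyl)amino]chroman-4-ol (tetrahedral adduct, C4 not defined) | CC(C)=CCC/C(C)=C/Cc1c(O[Si](C(C)C)(C(C)C)C(C)C)ccc2c1O[C@H](c1ccc(O[Si](C(C)C)(C(C)C)C(C)C)cc1)CC2(O[Li])N(C)OC | intermediate
17 | (2S)-8-[(2E)-3,7-dimethylocta-2,6-dien-1-yl]-7-[(triisopropylsilyl)oxy]-2-{4-[(triisopropylsilyl)oxy]phenyl}-2,3-dihydro-4H-chromen-4-one | CC(C)=CCC/C(C)=C/Cc1c(O[Si](C(C)C)(C(C)C)C(C)C)ccc2c1O[C@H](c1ccc(O[Si](C(C)C)(C(C)C)C(C)C)cc1)CC2=O | intermediate
18 | (2S)-7,4'-dihydroxy-8-geranylflavanone | CC(C)=CCC/C(C)=C/Cc1c(O)ccc2c1O[C@H](c1ccc(O)cc1)CC2=O | target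

**Step count and risks**

Total step count: 10. Longest linear sequence: 7 steps (steps 1, 2, 3, 4, 8, 9, 10, from 4-bromoresorcinol).

Steps most likely to fail:

1. Step 8 (Mitsunobu etherification). What may go wrong: the phenol carries two ortho substituents, so SN2 attack on the oxyphosphonium ion may be slow. The ion can then lose a proton from C3 (dehydration to the cinnamamide) or ionize to the para-silyloxybenzyl cation, which erodes the configuration at C2.
 Fallback, from 7, back at 18: ring B is added last to a flat chromone by catalyst-controlled conjugate addition, so no substitution at a benzylic carbinol is needed.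
 - Oxa-Michael addition of 7 to acrylonitrile (benzyltrimethylammonium hydroxide cat., 70 °C) should give 3-{6-bromo-2-[(2E)-3,7-dimethylocta-2,6-dien-1-yl]-3-[(triisopropylsilyl)oxy]phenoxy}propanenitrile F1.
 - Bromine–lithium exchange (t-BuLi, THF, −78 °C) with ring closure onto the nitrile, then mild aqueous HCl work-up, should give 8-[(2E)-3,7-dimethylocta-2,6-dien-1-yl]-7-[(triisopropylsilyl)oxy]-2,3-dihydro-4H-chromen-4-one F2. Ring C is still closed through C4–C4a.
 - Dehydrogenation with IBX (DMSO, 70 °C) should give 8-[(2E)-3,7-dimethylocta-2,6-dien-1-yl]-7-[(triisopropylsilyl)oxy]-4H-chromen-4-one F3.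
 - Asymmetric 1,4-addition of commercial 4-[(tert-butyldimethylsilyl)oxy]phenylboronic acid (Pd(OCOCF3)2, t-BuPyOx, NH4PF6, H2O, ClCH2CH2Cl, 60 °C; ligand enantiomer chosen to give the 2S series) should give (2S)-2-{4-[(tert-butyldimethylsilyl)oxy]phenyl}-8-[(2E)-3,7-dimethylocta-2,6-dien-1-yl]-7-[(triisopropylsilyl)oxy]-2,3-dihydro-4H-chromen-4-one F4.
 - The buffered fluoride of step 10 then removes both silyl groups to give 18.

2. Step 9 (bromine–lithium exchange and ring closure). What may go wrong: proton transfer from C3–H to the aryllithium or to t-BuLi, followed by β-elimination of the aryloxide, or intermolecular addition of t-BuLi to the amide before exchange.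
 Fallback, from 14, back at 17: the same C4–C4a bond is made by a chromium-mediated carbonyl addition, which involves no strong base.
 - An aromatic Finkelstein reaction (CuI cat., NaI, trans-N,N'-dimethylcyclohexane-1,2-diamine, dioxane, 110 °C) should give the aryl iodide (3S)-3-{2-[(2E)-3,7-dimethylocta-2,6-dien-1-yl]-6-iodo-3-[(triisopropylsilyl)oxy]phenoxy}-N-methoxy-N-methyl-3-{4-[(triisopropylsilyl)oxy]phenyl}propanamide F5.
 - DIBAL-H (THF, −78 °C) should reduce the Weinreb amide to (3S)-3-{2-[(2E)-3,7-dimethylocta-2,6-dien-1-yl]-6-iodo-3-[(triisopropylsilyl)oxy]phenoxy}-3-{4-[(triisopropylsilyl)oxy]phenyl}propanal F6.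
 - An intramolecular Nozaki–Hiyama–Kishi reaction (CrCl2, NiCl2 cat., DMF, rt) should close ring C to (2S)-8-[(2E)-3,7-dimethylocta-2,6-dien-1-yl]-7-[(triisopropylsilyl)oxy]-2-{4-[(triisopropylsilyl)oxy]phenyl}chroman-4-ol F7, as a mixture of C4 epimers.
 - Dess–Martin periodinane (NaHCO3, CH2Cl2) should oxidize it to 17.

3. Step 3 (acidic cleavage of the MOM ethers). What may go wrong: acid-promoted addition of a freed ortho-hydroxyl to the near double bond of the geranyl chain (chroman formation), or cation–olefin cyclization of the chain.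
 Fallback, from 1, back at 7: no acetal is used, so no acid is needed.
 - Silylation of the unhindered hydroxyl of 1 (para to bromine) with TIPSCl/imidazole (CH2Cl2, 0 °C) should give 2-bromo-5-[(triisopropylsilyl)oxy]phenol F8.
 - Treatment of F8 with NaH in toluene and then geranyl bromide 3 should C-alkylate the only free ortho position, the carbon between the two oxygens (ortho C-allylation of a phenoxide ion pair in a non-polar solvent), to give 7 directly.

**Further compounds**

F1 | step 8 | 3-{6-bromo-2-[(2E)-3,7-dimethylocta-2,6-dien-1-yl]-3-[(triisopropylsilyl)oxy]phenoxy}propanenitrile | CC(C)=CCC/C(C)=C/Cc1c(O[Si](C(C)C)(C(C)C)C(C)C)ccc(Br)c1OCCC#N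
F2 | step 8 | 8-[(2E)-3,7-dimethylocta-2,6-dien-1-yl]-7-[(triisopropylsilyl)oxy]-2,3-dihydro-4H-chromen-4-one | CC(C)=CCC/C(C)=C/Cc1c(O[Si](C(C)C)(C(C)C)C(C)C)ccc2c1OCCC2=O
F3 | step 8 | 8-[(2E)-3,7-dimethylocta-2,6-dien-1-yl]-7-[(triisopropylsilyl)oxy]-4H-chromen-4-one | CC(C)=CCC/C(C)=C/Cc1c(O[Si](C(C)C)(C(C)C)C(C)C)ccc2c1OC=CC2=O
F4 | step 8 | (2S)-2-{4-[(tert-butyldimethylsilyl)oxy]phenyl}-8-[(2E)-3,7-dimethylocta-2,6-dien-1-yl]-7-[(triisopropylsilyl)oxy]-2,3-dihydro-4H-chromen-4-one | CC(C)=CCC/C(C)=C/Cc1c(O[Si](C(C)C)(C(C)C)C(C)C)ccc2c1O[C@H](c1ccc(O[Si](C)(C)C(C)(C)C)cc1)CC2=O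
F5 | step 9 | (3S)-3-{2-[(2E)-3,7-dimethylocta-2,6-dien-1-yl]-6-iodo-3-[(triisopropylsilyl)oxy]phenoxy}-N-methoxy-N-methyl-3-{4-[(triisopropylsilyl)oxy]phenyl}propanamide | CC(C)=CCC/C(C)=C/Cc1c(O[Si](C(C)C)(C(C)C)C(C)C)ccc(I)c1O[C@H](c1ccc(O[Si](C(C)C)(C(C)C)C(C)C)cc1)CC(=O)N(C)OC
F6 | step 9 | (3S)-3-{2-[(2E)-3,7-dimethylocta-2,6-dien-1-yl]-6-iodo-3-[(triisopropylsilyl)oxy]phenoxy}-3-{4-[(triisopropylsilyl)oxy]phenyl}propanal | CC(C)=CCC/C(C)=C/Cc1c(O[Si](C(C)C)(C(C)C)C(C)C)ccc(I)c1O[C@H](c1ccc(O[Si](C(C)C)(C(C)C)C(C)C)cc1)CC=O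
F7 | step 9 | (2S)-8-[(2E)-3,7-dimethylocta-2,6-dien-1-yl]-7-[(triisopropylsilyl)oxy]-2-{4-[(triisopropylsilyl)oxy]phenyl}chroman-4-ol (C4 epimers) | CC(C)=CCC/C(C)=C/Cc1c(O[Si](C(C)C)(C(C)C)C(C)C)ccc2c1O[C@H](c1ccc(O[Si](C(C)C)(C(C)C)C(C)C)cc1)CC2O
F8 | step 3 | 2-bromo-5-[(triisopropylsilyl)oxy]phenol | Oc1cc(O[Si](C(C)C)(C(C)C)C(C)C)ccc1Br
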